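## Retrosynthetic overview

1. The target is cut between chain carbon C1' and ring carbon C3. In the last step, unprotected 2,5-dihydroxy-1,4-benzoquinone takes up the (E)-nonadec-14-enyl radical, released with loss of CO2 from bis[(E)-icos-15-enoyl] peroxide (decarboxylative radical C–H alkylation, no protecting groups).
2. Enabling feature: in the six-membered quinone ring (C1=O, C2–OH, C3–H, C4=O, C5–OH, C6–H), C3 and C6 are the only C–H carbons and are equivalent by symmetry. Each is the β-carbon of an enone, C1(=O)–C2(OH)=C3. Radical addition there leaves a radical on C2 between the OH donor and the C1=O acceptor, and this radical is easily oxidised back to the quinone. The chain alkene C14'=C15' is an unactivated 1,2-dialkyl alkene thirteen CH2 groups away and stays a spectator.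
3. In polar terms both carbons are donors: C3 is the α-carbon of the vinylogous acid HO–C2=C3–C4=O, and C1' is a carboxylate-derived carbanion equivalent. The radical path joins them, with the O–O bond as built-in oxidant and CO2 as traceless activating group.
4. (E)-Icos-15-enoic acid: C15=C16 comes from a Julia–Kocienski olefination of methyl 15-oxopentadecanoate (C1–C15, from ω-pentadecalactone) with pentyl phenyltetrazolyl sulfone (C16–C20).
5. Rings: no ring is formed. The quinone ring is bought intact, and the 16-membered lactone ring of the starting material is opened in step 1.

Key step: step 8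

Remark: ω-pentadecalactone, 1-bromopentane, 1-phenyl-1H-tetrazole-5-thiol and 2,5-dihydroxy-1,4-benzoquinone are taken as commercial. The hydroxyquinone is treated in the tautomer drawn in the target SMILES.

## Route

Step 1
Reactants: 1 ω-pentadecalactone (oxacyclohexadecan-2-one)
Product: 2 methyl 15-hydroxypentadecanoate
Conditions: MeOH, H2SO4 (cat.), reflux
Reagents that add atoms: methanol, CO
Why: Acid-catalysed transesterification (Fischer-type methanolysis) should open the unstrained macrolactone because methanol as solvent drives the equilibrium to the open hydroxy ester.

Step 2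
Reactants: 2 methyl 15-hydroxypentadecanoate
Product: 3 methyl 15-oxopentadecanoate
Conditions: TEMPO (cat.), PhI(OAc)2, CH2Cl2, rt
Reagents that add atoms: none
Why: The oxoammonium-mediated TEMPO/PhI(OAc)2 oxidation of a primary alcohol in anhydrous CH2Cl2 should stop at the aldehyde and leave the methyl ester untouched.

Step 3
Reactants: 4 1-bromopentane; 5 1-phenyl-1H-tetrazole-5-thiol
Product: 6 5-(pentylsulfanyl)-1-phenyl-1H-tetrazole
Conditions: K2CO3, acetone, reflux
Reagents that add atoms: none
Why: SN2 S-alkylation of the soft thiolate of 5 by an unhindered primary bromide (Williamson-type thioether synthesis) should be clean and selective for sulfur.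

Step 4
Reactants: 6 5-(pentylsulfanyl)-1-phenyl-1H-tetrazole
Product: 7 5-(pentylsulfonyl)-1-phenyl-1H-tetrazole
Conditions: 30% aq. H2O2, (NH4)6Mo7O24·4H2O (cat.), EtOH, 0 °C → rt
Reagents that add atoms: hydrogen peroxide, OO
Why: Molybdate-catalysed peroxide oxidation should take the sulfide through the sulfoxide to the sulfone, and no other oxidisable group is present.

Step 5
Reactants: 7 5-(pentylsulfonyl)-1-phenyl-1H-tetrazole; 3 methyl 15-oxopentadecanoate
Product: 9 methyl (E)-icos-15-enoate, via potassium sulfonyl carbanion 8 (not isolated)
Conditions: 7, KN(SiMe3)2, DME, −55 °C; then 3, −55 °C → rt; aq. NH4Cl; chromatography on AgNO3-impregnated SiO2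
Reagents that add atoms: none
Why: In this Julia–Kocienski olefination carbanion 8 should add to the aldehyde through an open transition state favoured by potassium in DME to give mainly the anti β-alkoxy sulfone, whose Smiles rearrangement and antiperiplanar loss of SO2 and tetrazololate set the E alkene, while 8 is too weak a base to enolise the methyl ester.

Step 6
Reactants: 9 methyl (E)-icos-15-enoate
Product: 11 (E)-icos-15-enoic acid, via lithium (E)-icos-15-enoate 10 (not isolated)
Conditions: LiOH·H2O, THF/MeOH/H2O, rt; then 1 M HCl
Reagents that add atoms: lithium hydroxide, [Li+].[OH-]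
Why: Saponification of an unhindered methyl ester followed by acidification should give the free acid without touching the isolated E alkene.

Step 7
Reactants: 11 (E)-icos-15-enoic acid (two molecules)
Product: 13 bis[(E)-icos-15-enoyl] peroxide, via (E)-icos-15-eneperoxoic acid 12 (not isolated)
Conditions: 30% aq. H2O2 (0.5 equiv), DCC, DMAP (cat.), CH2Cl2, −15 → 0 °C, dark; short SiO2 filtration, kept below 25 °C
Reagents that add atoms: hydrogen peroxide, OO
Why: Carbodiimide (Steglich-type) activation should acylate H2O2 twice, first to peracid 12 and then to the symmetrical diacyl peroxide faster than 12 can transfer oxygen to the unactivated 1,2-dialkyl alkene at −15 °C, a preparation known for unsaturated aliphatic acids.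

Step 8
Reactants: 13 bis[(E)-icos-15-enoyl] peroxide; 14 2,5-dihydroxy-1,4-benzoquinone
Product: 17 2,5-dihydroxy-3-[(E)-nonadec-14-enyl]-1,4-benzoquinone (target), via (E)-nonadec-14-enyl radical 15 (not isolated), via ring adduct radical 16 (not isolated)
Conditions: 14 (3 equiv), AcOH, 95 °C, Ar; 13 added in portions
Reagents that add atoms: none
Why: At 95 °C the O–O bond of 13 breaks and the acyloxy radicals lose CO2 to give the nucleophilic primary radical 15, which adds to the unsubstituted ring carbon C3 of 14, the β-carbon of the enone C1(=O)–C2(OH)=C3, to give radical 16 centred on C2 between the donor OH and the acceptor C1=O; 16 is oxidised by electron transfer to a further molecule of 13 and loses the C3 proton, which restores the quinone and releases one carboxylate (recovered as 11) plus a new radical 15, so that a chain runs. The closest known reaction type is the homolytic alkylation of hydroxyquinones with diacyl peroxides in hot acetic acid (a Minisci-type substitution), which is established for 2,5-dihydroxy-1,4-benzoquinone itself with saturated long-chain peroxides. In polar terms both carbons are donors (C3 is the α-carbon of the vinylogous acid HO–C2=C3–C4=O, the chain carbon is a carboxylate-derived carbanion equivalent), so the radical pathway with the peroxide as built-in oxidant is what allows their union without any protecting or activating group on the ring. No ring is closed and no stereocentre remains (the sp3 centre C3 of 16 is erased on re-oxidation), and the E geometry set in step 5 should stay untouched because no reversibly adding radical such as thiyl or halogen is present. Site selectivity is secured by the substrate, since C3 and C6 are the only C–H carbons and are equivalent by symmetry, and mono- over dialkylation is secured by the threefold excess of cheap 14 and by the lower electrophilicity of the alkylated quinone. Chemoselectivity for the ring over the chain alkene rests on the much faster addition of alkyl radicals to quinones than to unactivated 1,2-dialkyl alkenes, and closure of 15 onto its own alkene would need a 14- or 15-membered transition state.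

## Compound list

1 | ω-pentadecalactone (oxacyclohexadecan-2-one) | O=C1CCCCCCCCCCCCCCO1 | starting material
2 | methyl 15-hydroxypentadecanoate | COC(=O)CCCCCCCCCCCCCCO | intermediate
3 | methyl 15-oxopentadecanoate | COC(=O)CCCCCCCCCCCCCC=O | intermediate
4 | 1-bromopentane | CCCCCBr | starting material
5 | 1-phenyl-1H-tetrazole-5-thiol | Sc1nnnn1-c1ccccc1 | starting material
6 | 5-(pentylsulfanyl)-1-phenyl-1H-tetrazole | CCCCCSc1nnnn1-c1ccccc1 | intermediate
7 | 5-(pentylsulfonyl)-1-phenyl-1H-tetrazole | CCCCCS(=O)(=O)c1nnnn1-c1ccccc1 | intermediate
8 | potassium 1-[(1-phenyl-1H-tetrazol-5-yl)sulfonyl]pentan-1-ide | [K+].CCCC[CH-]S(=O)(=O)c1nnnn1-c1ccccc1 | intermediate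
9 | methyl (E)-icos-15-enoate | CCCC/C=C/CCCCCCCCCCCCCC(=O)OC | intermediate
10 | lithium (E)-icos-15-enoate | [Li+].CCCC/C=C/CCCCCCCCCCCCCC(=O)[O-] | intermediate
11 | (E)-icos-15-enoic acid | CCCC/C=C/CCCCCCCCCCCCCC(=O)O | intermediate
12 | (E)-icos-15-eneperoxoic acid | CCCC/C=C/CCCCCCCCCCCCCC(=O)OO | intermediate
13 | bis[(E)-icos-15-enoyl] peroxide | CCCC/C=C/CCCCCCCCCCCCCC(=O)OOC(=O)CCCCCCCCCCCCC/C=C/CCCC | intermediate
14 | 2,5-dihydroxy-1,4-benzoquinone | O=C1C=C(O)C(=O)C=C1O | starting material
15 | (E)-nonadec-14-en-1-yl radical | CCCC/C=C/CCCCCCCCCCCC[CH2] | intermediate
16 | C2-centred radical from addition of 15 to C3 of 14 (C3 sp3, racemic, transient) | CCCC/C=C/CCCCCCCCCCCCCC1[C](O)C(=O)C=C(O)C1=O | intermediate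
17 | 2,5-dihydroxy-3-[(E)-nonadec-14-enyl]-1,4-benzoquinone | CCCC/C=C/CCCCCCCCCCCCCC1=C(O)C(=O)C=C(O)C1=O | target

## Step count and risks

Total step count: 8
Longest linear sequence: 6 steps (1, 2, 5, 6, 7, 8)

**Step 8 (radical alkylation).** Cage recombination and dimerisation of the chain radical, allylic hydrogen abstraction and a second alkylation at C6 may erode the conversion to the monoalkylated quinone.
- The fallback is polar instead of radical, so the chain carbon becomes an acceptor. It sets out from 9 and comes back at 17.
- The potassium enolate of 9 (KN(SiMe3)2, THF, −78 °C) is hydroxylated with 2-(phenylsulfonyl)-3-phenyloxaziridine to racemic methyl (E)-2-hydroxyicos-15-enoate F1.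
- LiAlH4 (THF, 0 °C) reduces this to racemic (E)-icos-15-ene-1,2-diol F2, and NaIO4 (THF/H2O, rt) cleaves the glycol to (E)-nonadec-14-enal F3.
- A three-component reductive alkylation then joins F3, 14 and diethyl 2,6-dimethyl-1,4-dihydropyridine-3,5-dicarboxylate (Hantzsch ester) under L-proline catalysis (CH2Cl2, rt).
- Knoevenagel condensation at the nucleophilic C3 gives 5-hydroxy-3-[(E)-nonadec-14-enylidene]cyclohex-5-ene-1,2,4-trione F4. This accepts hydride at the exocyclic carbon and tautomerises to 17. The isolated alkene is inert to every reagent on this way.

**Step 7 (peroxide formation).** Oxygen transfer from the transient peracid to the chain alkene, incomplete second acylation and premature O–O homolysis during isolation may spoil the radical precursor.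
- The fallback uses no preformed O–O compound. It sets out from 11 and comes back at 17, bypassing 13.
- The free acid 11 is decarboxylated oxidatively in the presence of excess 14 (AgNO3 cat., (NH4)2S2O8 added slowly, MeCN/H2O, 65 °C; silver-catalysed Minisci-type quinone alkylation).
- Divalent silver, formed from monovalent silver and persulfate, oxidises the carboxylate to the same radical 15. The adduct 16 is oxidised onward by persulfate or divalent silver.
- Slow persulfate addition and a generous AgNO3 loading should let monovalent silver, not the chain alkene, consume the sulfate radical anion. No new compound arises on this way (entry F0).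

**Step 5 (olefination).** Incomplete anti selectivity in the addition of the metalated sulfone would leave Z isomer that is hard to remove. Self-condensation of the sulfone or aldol reaction of the enolisable aldehyde may also compete.
- In the fallback the geometry comes from a syn hydrometalation instead of an olefination. It sets out from 3 and comes back at 9.
- Seyferth–Gilbert homologation with the Ohira–Bestmann reagent (dimethyl (1-diazo-2-oxopropyl)phosphonate, K2CO3, MeOH, rt) gives methyl hexadec-15-ynoate F5.
- Hydrozirconation with Cp2Zr(H)Cl (THF, rt) and iodinolysis (I2, 0 °C) give methyl (E)-16-iodohexadec-15-enoate F6. Syn addition to the terminal alkyne fixes the geometry.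
- Negishi coupling with n-BuZnBr (Pd(dppf)Cl2 cat., THF, rt) proceeds with retention and gives 9.

## Further compounds

F1 | step 8 | methyl (E)-2-hydroxyicos-15-enoate (racemic) | CCCC/C=C/CCCCCCCCCCCCC(O)C(=O)OC
F2 | step 8 | (E)-icos-15-ene-1,2-diol (racemic) | CCCC/C=C/CCCCCCCCCCCCC(O)CO
F3 | step 8 | (E)-nonadec-14-enal | CCCC/C=C/CCCCCCCCCCCCC=O
F4 | step 8 | 5-hydroxy-3-[(E)-nonadec-14-enylidene]cyclohex-5-ene-1,2,4-trione | CCCC/C=C/CCCCCCCCCCCCC=C1C(=O)C(=O)C=C(O)C1=O
F0 | step 7 | none | none
F5 | step 5 | methyl hexadec-15-ynoate | C#CCCCCCCCCCCCCCC(=O)OC
F6 | step 5 | methyl (E)-16-iodohexadec-15-enoate | I/C=C/CCCCCCCCCCCCCC(=O)OC
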